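**Plan**

1. Retrosynthesis (bicycle numbered C-1 to C-10, C-11 = CH2 on C-9, C-15 = carbon on C-10): cut C-11–C-1′ of the side chain (sulfone alkylation, then desulfonylation) into an ω-silyloxy farnesyl bromide and a bicyclic C-11 sulfone.
2. In the bicycle cut C-1–C-2 and C-5–C-10 together (intramolecular Diels–Alder), then C-3–C-4 (Stille), C-4=C-5 (iodo-olefination) and C-9–C-10 (epoxide opening), back to geraniol and 2-bromoallyl alcohol.
3. Enabling feature: O-3 on ring A makes C-2=C-3–C-4=C-5 a 2-silyloxydiene (the second C-4 methyl is added later through the enol ether). The C-10 methyl is carried as the carbonyl C-15 of an α-methylene-γ-butyrolactone closed on O-11, whose exocyclic C-1=C-10 bond is the dienophile; lactol formation and Wolff–Kishner reduction later turn C-15 into the methyl and free HO-11.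
4. Forward order: acyclic C-8/C-9 stereodiad → lactone → (Z)-diene → rings A and B in one cycloaddition → C-4 methylation, C-3 reduction, lactone removal → C-11 sulfone → side chain → deprotection.
5. Stereochemistry: C-8 and C-9 from Sharpless epoxidation of geraniol and SN2 inversion at C-9; C-5 and C-10 (cis A/B junction) from the Z diene geometry and the lactone-bound dienophile face; C-3 from CBS reduction; the E alkenes from (E,E)-farnesol and E-selective SeO2 hydroxylation.

Key step: step 10

Remark: the target SMILES places H-5 on the same face as the C-10 methyl (cis A/B junction; 3S,5S,8R,9R,10S) and the route is built for exactly this stereoisomer; bicyclic intermediates are named as 5β-drimanes (β = face of C-15; 8β-CH3, 9α-H, C-12 = methyl on C-8).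

**Route**

Step 1
Reactants: 1 2-bromoprop-2-en-1-ol
Product: 2 2-[(2-bromoprop-2-en-1-yl)oxy]oxane (racemic)
Conditions: 3,4-dihydro-2H-pyran, PPTS (cat.), CH2Cl2, rt
Reagents that add atoms: 3,4-dihydro-2H-pyran, C1=COCCC1
Why: Acid-catalysed addition of the alcohol to the enol ether (tetrahydropyranyl acetal formation) masks the hydroxyl with a group that has no acidic proton and cannot migrate to the later carbanion.

Step 2
Reactants: 3 geraniol
Product: 4 (2R,3R)-2,3-epoxygeraniol
Conditions: Ti(OiPr)4 (5 mol %), D-(−)-diethyl tartrate (6 mol %), t-BuOOH, 4 Å MS, CH2Cl2, −20 °C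
Reagents that add atoms: tert-butyl hydroperoxide, CC(C)(C)OO
Why: Sharpless asymmetric epoxidation with the D-(−)-tartrate catalyst should epoxidise only the allylic alcohol, on the face that gives the (2R,3R)-epoxide, which fixes C-8 and (after inversion) C-9.

Step 3
Reactants: 4 (2R,3R)-2,3-epoxygeraniol; 2 2-[(2-bromoprop-2-en-1-yl)oxy]oxane
Product: 6 (2S,3R)-3,7-dimethyl-2-[3-(oxan-2-yloxy)prop-1-en-2-yl]oct-6-ene-1,3-diol, via Grignard reagent 5 (not isolated)
Conditions: 2 (3 equiv), Mg, THF, 40 °C; then CuI (10 mol %), 4, THF, −30 to 0 °C; aq NH4Cl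
Reagents that add atoms: none
Why: Copper-catalysed SN2 opening of a 2,3-epoxy alcohol by an alkenyl Grignard reagent should occur at the secondary epoxide carbon (the other is fully substituted) with inversion, which creates the C-9–C-10 bond and sets C-9 anti to the C-8 oxygen.

Step 4
Reactants: 6 diol tetrahydropyranyl ether
Product: 7 (2S,3R)-2-(3-hydroxyprop-1-en-2-yl)-3,7-dimethyloct-6-ene-1,3-diol
Conditions: PPTS (cat.), MeOH, 40 °C
Reagents that add atoms: none
Why: Acid-catalysed acetal exchange with methanol removes the tetrahydropyranyl group under conditions that leave the tertiary alcohol and both alkenes untouched.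

Step 5
Reactants: 7 triol
Product: 9 (4S)-4-[(2R)-2-hydroxy-6-methylhept-5-en-2-yl]-3-methylideneoxolan-2-one, via lactol 8 (not isolated)
Conditions: activated MnO2 (excess), CH2Cl2, rt
Reagents that add atoms: none
Why: MnO2 oxidises only the allylic alcohol to the enal, the primary C-11 hydroxyl closes the five-membered lactol faster than the hindered tertiary one, and further oxidation of this allylic lactol should give the α-methylene-γ-butyrolactone (oxidative lactonisation of a 2-methylene-1,4-diol).

Step 6
Reactants: 9 hydroxy lactone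
Product: 10 (4S)-3-methylidene-4-[(2R)-6-methyl-2-(triethylsilyloxy)hept-5-en-2-yl]oxolan-2-one
Conditions: Et3SiOTf, 2,6-lutidine, CH2Cl2, −78 to 0 °C
Reagents that add atoms: triethylsilyl triflate, CC[Si](CC)(CC)OS(=O)(=O)C(F)(F)F
Why: Silyl triflate silylation of the tertiary alcohol blocks both acyl migration to O-8 and lactol formation with the aldehyde made in the next step.

Step 7
Reactants: 10 silyl ether lactone
Product: 12 (4R)-4-[(3S)-4-methylidene-5-oxooxolan-3-yl]-4-(triethylsilyloxy)pentanal, via ozonide 11 (not isolated)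
Conditions: O3, CH2Cl2, −78 °C (indicator end point); then PPh3, −78 °C to rt
Reagents that add atoms: ozone, [O-][O+]=O
Why: Ozonolysis with reductive work-up cleaves the electron-rich trisubstituted alkene to the C-5 aldehyde, while the electron-poor conjugated methylene lactone reacts far more slowly.

Step 8
Reactants: 12 aldehyde
Product: 13 (4S)-4-[(2R,5Z)-6-iodo-2-(triethylsilyloxy)hept-5-en-2-yl]-3-methylideneoxolan-2-one
Conditions: EtPPh3I, n-BuLi, THF, rt; I2, −78 °C; NaN(SiMe3)2, −78 °C; then 12, −78 to −20 °C
Reagents that add atoms: ethyltriphenylphosphonium iodide, CC[P+](c1ccccc1)(c1ccccc1)c1ccccc1.[I-]; iodine, II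
Why: Stork–Zhao-type Wittig iodo-olefination with the α-iodoethylidene ylide at low temperature is kinetically Z-selective (iodine cis to the chain), which places the future C-3 on the inside position required for the diene.

Step 9
Reactants: 13 (Z)-vinyl iodide
Product: 15 (4S)-3-methylidene-4-[(2R,5Z)-6-methyl-7-oxo-2-(triethylsilyloxy)oct-5-en-2-yl]oxolan-2-one, via ethoxydiene 14 (not isolated)
Conditions: tributyl(1-ethoxyvinyl)stannane, Pd(PPh3)4 (5 mol %), CuI (10 mol %), DMF, 23 °C; then 1 M HCl, THF, 0 °C
Reagents that add atoms: tributyl(1-ethoxyvinyl)stannane, CCCC[Sn](CCCC)(CCCC)C(=C)OCC; water, O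
Why: Stille cross-coupling proceeds with retention of alkene geometry, and the 1-ethoxyvinyl group serves as an acetyl anion equivalent that is unmasked by cold dilute acid before the dienyl ether can cyclise.

Step 10
Reactants: 15 (Z)-enone lactone
Product: 17 3,8α-bis(triethylsilyloxy)-14-nor-5β-drim-3-en-15,11-olide, via silyloxydiene 16 (not isolated)
Conditions: Et3SiOTf, Et3N, CH2Cl2, −78 °C; aq NaHCO3 work-up; then PhMe, BHT, 90 °C
Reagents that add atoms: triethylsilyl triflate, CC[Si](CC)(CC)OS(=O)(=O)C(F)(F)F
Why: Soft enolisation of the methyl ketone gives the (Z)-2-silyloxydiene C-2=C-3(OSiEt3)–C-4(CH3)=C-5, which on warming undergoes a normal-electron-demand intramolecular Diels–Alder reaction (type 1, four-atom tether C-6 to C-9) with the exocyclic C-1=C-10 bond of the α-methylene-γ-butyrolactone; the closest known reaction type is the thermal cycloaddition of 2-silyloxy-1,3,9-decatrienes that carry an acrylate-type dienophile. Ring A closes as the [4+2] cyclohexene ring by forming C-1–C-2 and C-5–C-10 (nucleophilic diene terminus C-2 onto the β-carbon C-1, matching the polarisation of both partners), and ring B closes at the same time as the six-membered tether ring through the new C-5–C-10 bond. C-5: because the tether sits on the inside (Z) position of the diene terminus, only the transition state with the tether exo and the lactone carbonyl endo can be reached, which puts H-5 cis to C-15, that is the cis A/B junction. C-10: the dienophile carbon is trigonal within the nearly planar lactone and the diene is anchored through C-8 on the neighbouring C-9, so the diene can reach only the lactone face that carries C-8, which fixes C-10 relative to C-9 and C-8. The step therefore needs ring-fusion (cis against trans) and π-facial selectivity, secured by the Z diene geometry and by the lactone ring with its C-9 stereocenter respectively, while regioselectivity is enforced by the tether.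

Step 11
Reactants: 17 silyl enol ether lactone
Product: 18 3-oxo-8α-(triethylsilyloxy)-5β-driman-15,11-olide
Conditions: TASF (1.05 equiv), MeI, THF, −40 to 0 °C
Reagents that add atoms: iodomethane, CI
Why: Fluoride cleaves the silyl enol ether to a regiodefined naked enolate that is C-methylated at C-4 (regiospecific enolate alkylation of a silyl enol ether), giving the gem-dimethyl group without creating a stereocenter.

Step 12
Reactants: 18 keto lactone
Product: 19 3β-hydroxy-8α-(triethylsilyloxy)-5β-driman-15,11-olide (3S)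
Conditions: (R)-2-methyl-CBS-oxazaborolidine (20 mol %), BH3·SMe2, THF, −20 °C; MeOH
Reagents that add atoms: none
Why: In this Corey–Bakshi–Shibata reduction the oxazaborolidine differentiates the quaternary C-4 flank from the C-2 methylene, so the (R)-catalyst should deliver hydride to the face giving the (3S)-alcohol under reagent control, which is chosen because the flexible cis-decalin offers no dependable substrate bias.

Step 13
Reactants: 19 hydroxy lactone
Product: 20 15,11-epoxy-8α-(triethylsilyloxy)-5β-drimane-3β,15-diol (lactol; C-15 anomers)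
Conditions: i-Bu2AlH (3 equiv), CH2Cl2, −78 °C; Rochelle salt
Reagents that add atoms: none
Why: Partial reduction of the lactone by i-Bu2AlH stops at the lactol because the tetrahedral aluminium acetal is stable at −78 °C.

Step 14
Reactants: 20 lactol
Product: 22 5β-drimane-3β,8α,11-triol, via hydrazone 21 (not isolated)
Conditions: N2H4·H2O, KOH, diethylene glycol, 130 °C then 200 °C
Reagents that add atoms: none
Why: Wolff–Kishner reduction (Huang-Minlon procedure) of the lactol through its ring-opened hydroxy aldehyde hydrazone converts C-15 into the C-10 methyl and frees the C-11 hydroxyl, while the hot alkaline glycol also cleaves the tertiary silyl ether.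

Step 15
Reactants: 22 triol
Product: 23 11-(phenylsulfanyl)-5β-drimane-3β,8α-diol
Conditions: PhSSPh, PBu3, pyridine, 50 °C
Reagents that add atoms: diphenyl disulfide, c1ccc(SSc2ccccc2)cc1
Why: The Mukaiyama–Hata redox condensation activates only the primary C-11 hydroxyl as an alkoxyphosphonium ion that thiolate displaces by SN2, the hindered secondary and tertiary hydroxyls staying free.

Step 16
Reactants: 23 sulfide
Product: 24 11-(phenylsulfonyl)-5β-drimane-3β,8α-diol
Conditions: mCPBA (2.2 equiv), NaHCO3, CH2Cl2, 0 °C to rt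
Reagents that add atoms: 3-chloroperbenzoic acid, OOC(=O)c1cccc(Cl)c1
Why: Peracid oxidation of the sulfide to the sulfone is clean here because the bicycle holds no alkene or other oxidisable group.

Step 17
Reactants: 25 (2E,6E)-farnesol
Product: 26 (2E,6E)-farnesyl acetate
Conditions: Ac2O, pyridine, DMAP (cat.), CH2Cl2, rt
Reagents that add atoms: acetic anhydride, CC(=O)OC(C)=O
Why: Acetylation protects the allylic alcohol and deactivates the neighbouring alkene toward the allylic oxidation that follows.

Step 18
Reactants: 26 farnesyl acetate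
Product: 27 (2E,6E,10E)-12-hydroxyfarnesyl acetate
Conditions: SeO2 (cat.), t-BuOOH, salicylic acid (cat.), CH2Cl2, rt
Reagents that add atoms: selenium dioxide, O=[Se]=O; tert-butyl hydroperoxide, CC(C)(C)OO
Why: SeO2-catalysed allylic hydroxylation (ene reaction then [2,3]-sigmatropic shift) is selective for the (E)-methyl of the terminal isopropylidene group and should give the (10E)-allylic alcohol.

Step 19
Reactants: 27 hydroxy acetate
Product: 28 (2E,6E,10E)-12-(tert-butyldimethylsilyloxy)farnesyl acetate
Conditions: TBSCl, imidazole, DMF, rt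
Reagents that add atoms: tert-butyldimethylsilyl chloride, CC(C)(C)[Si](C)(C)Cl
Why: Standard silylation of the primary allylic alcohol gives an ether that survives the organolithium coupling and the amalgam reduction.

Step 20
Reactants: 28 silyloxy acetate
Product: 29 (2E,6E,10E)-12-(tert-butyldimethylsilyloxy)farnesol
Conditions: K2CO3 (cat.), MeOH, rt
Reagents that add atoms: none
Why: Base-catalysed transesterification with methanol removes the acetate without touching the silyl ether.

Step 21
Reactants: 29 allylic alcohol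
Product: 30 (2E,6E,10E)-12-(tert-butyldimethylsilyloxy)farnesyl bromide
Conditions: CBr4, PPh3, CH2Cl2, 0 °C
Reagents that add atoms: tetrabromomethane, BrC(Br)(Br)Br
Why: The Appel reaction converts the primary allylic alcohol into the bromide by SN2 under neutral conditions, without allylic transposition or loss of alkene geometry.

Step 22
Reactants: 24 11-(phenylsulfonyl)-5β-drimane-3β,8α-diol; 30 silyloxy farnesyl bromide
Product: 32 11-(phenylsulfonyl)-30-O-(tert-butyldimethylsilyl) derivative of the target (C-11 epimers), via trilithio sulfone 31 (not isolated)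
Conditions: 24, n-BuLi (3.2 equiv), THF/HMPA, −78 to −40 °C; then 30, −78 °C; aq NH4Cl
Reagents that add atoms: none
Why: In this Julia-type alkylation the α-sulfonyl carbanion is far more nucleophilic than the two lithium alkoxides and should displace the primary allylic bromide by SN2 without touching the alkene geometry, the new C-11 stereocenter being removed in the next step.

Step 23
Reactants: 32 coupled sulfone
Product: 33 30-O-(tert-butyldimethylsilyl) derivative of the target
Conditions: sodium amalgam (6 % Na), Na2HPO4, MeOH/THF, −20 °C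
Reagents that add atoms: none
Why: Reductive desulfonylation by electron transfer removes the non-allylic sulfone without double-bond migration, the buffer protecting the silyl ether and the alcohols.

Step 24
Reactants: 33 silyl ether
Product: 34 target
Conditions: Bu4NF, THF, rt
Reagents that add atoms: none
Why: Fluoride-mediated desilylation frees the primary allylic alcohol under conditions that leave the three alkenes and the tertiary alcohol unchanged.

**Compound list**

1 | 2-bromoprop-2-en-1-ol | OCC(Br)=C | starting material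
2 | 2-[(2-bromoprop-2-en-1-yl)oxy]oxane (racemic) | C=C(Br)COC1CCCCO1 | intermediate
3 | geraniol | CC(C)=CCC/C(C)=C/CO | starting material
4 | [(2R,3R)-3-methyl-3-(4-methylpent-3-en-1-yl)oxiran-2-yl]methanol | CC(C)=CCC[C@@]1(C)O[C@@H]1CO | intermediate
5 | [3-(oxan-2-yloxy)prop-1-en-2-yl]magnesium bromide | C=C([Mg]Br)COC1CCCCO1 | intermediate
6 | (2S,3R)-3,7-dimethyl-2-[3-(oxan-2-yloxy)prop-1-en-2-yl]oct-6-ene-1,3-diol (acetal epimers) | CC(C)=CCC[C@@](C)(O)[C@H](CO)C(=C)COC1CCCCO1 | intermediate
7 | (2S,3R)-2-(3-hydroxyprop-1-en-2-yl)-3,7-dimethyloct-6-ene-1,3-diol | CC(C)=CCC[C@@](C)(O)[C@H](CO)C(=C)CO | intermediate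
8 | (4S)-4-[(2R)-2-hydroxy-6-methylhept-5-en-2-yl]-3-methylideneoxolan-2-ol (anomers) | CC(C)=CCC[C@@](C)(O)[C@@H]1COC(O)C1=C | intermediate
9 | (4S)-4-[(2R)-2-hydroxy-6-methylhept-5-en-2-yl]-3-methylideneoxolan-2-one | CC(C)=CCC[C@@](C)(O)[C@@H]1COC(=O)C1=C | intermediate
10 | (4S)-3-methylidene-4-[(2R)-6-methyl-2-(triethylsilyloxy)hept-5-en-2-yl]oxolan-2-one | CC(C)=CCC[C@@](C)(O[Si](CC)(CC)CC)[C@@H]1COC(=O)C1=C | intermediate
11 | secondary ozonide (1,2,4-trioxolane) of 10 at the trisubstituted alkene | CC1(C)OOC(CC[C@@](C)(O[Si](CC)(CC)CC)[C@@H]2COC(=O)C2=C)O1 | intermediate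
12 | (4R)-4-[(3S)-4-methylidene-5-oxooxolan-3-yl]-4-(triethylsilyloxy)pentanal | O=CCC[C@@](C)(O[Si](CC)(CC)CC)[C@@H]1COC(=O)C1=C | intermediate
13 | (4S)-4-[(2R,5Z)-6-iodo-2-(triethylsilyloxy)hept-5-en-2-yl]-3-methylideneoxolan-2-one | C/C(I)=C/CC[C@@](C)(O[Si](CC)(CC)CC)[C@@H]1COC(=O)C1=C | intermediate
14 | (4S)-4-[(2R,5Z)-7-ethoxy-6-methyl-2-(triethylsilyloxy)octa-5,7-dien-2-yl]-3-methylideneoxolan-2-one | C=C(OCC)/C(C)=C\CC[C@@](C)(O[Si](CC)(CC)CC)[C@@H]1COC(=O)C1=C | intermediate
15 | (4S)-3-methylidene-4-[(2R,5Z)-6-methyl-7-oxo-2-(triethylsilyloxy)oct-5-en-2-yl]oxolan-2-one | CC(=O)/C(C)=C\CC[C@@](C)(O[Si](CC)(CC)CC)[C@@H]1COC(=O)C1=C | intermediate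
16 | (4S)-4-[(2R,5Z)-6-methyl-2,7-bis(triethylsilyloxy)octa-5,7-dien-2-yl]-3-methylideneoxolan-2-one | C=C(O[Si](CC)(CC)CC)/C(C)=C\CC[C@@](C)(O[Si](CC)(CC)CC)[C@@H]1COC(=O)C1=C | intermediate
17 | 3,8α-bis(triethylsilyloxy)-14-nor-5β-drim-3-en-15,11-olide (H-5, C-15 and C-11 β; H-9 α; 8β-CH3) | O=C1OC[C@@H]2[C@]13CCC(O[Si](CC)(CC)CC)=C(C)[C@H]3CC[C@@]2(C)O[Si](CC)(CC)CC | intermediate
18 | 3-oxo-8α-(triethylsilyloxy)-5β-driman-15,11-olide | O=C1OC[C@@H]2[C@]13CCC(=O)C(C)(C)[C@H]3CC[C@@]2(C)O[Si](CC)(CC)CC | intermediate
19 | (3S)-3β-hydroxy-8α-(triethylsilyloxy)-5β-driman-15,11-olide | O=C1OC[C@@H]2[C@]13CC[C@H](O)C(C)(C)[C@H]3CC[C@@]2(C)O[Si](CC)(CC)CC | intermediate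
20 | 15,11-epoxy-8α-(triethylsilyloxy)-5β-drimane-3β,15-diol (C-15 anomers) | OC1OC[C@@H]2[C@]13CC[C@H](O)C(C)(C)[C@H]3CC[C@@]2(C)O[Si](CC)(CC)CC | intermediate
21 | hydrazone of 3β,11-dihydroxy-8α-(triethylsilyloxy)-5β-driman-15-al | OC[C@@H]1[C@@]2(C=NN)CC[C@H](O)C(C)(C)[C@H]2CC[C@@]1(C)O[Si](CC)(CC)CC | intermediate
22 | 5β-drimane-3β,8α,11-triol | OC[C@@H]1[C@@]2(C)CC[C@H](O)C(C)(C)[C@H]2CC[C@@]1(C)O | intermediate
23 | 11-(phenylsulfanyl)-5β-drimane-3β,8α-diol | c1ccccc1SC[C@@H]1[C@@]2(C)CC[C@H](O)C(C)(C)[C@H]2CC[C@@]1(C)O | intermediate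
24 | 11-(phenylsulfonyl)-5β-drimane-3β,8α-diol | O=S(=O)(c1ccccc1)C[C@@H]1[C@@]2(C)CC[C@H](O)C(C)(C)[C@H]2CC[C@@]1(C)O | intermediate
25 | (2E,6E)-farnesol | CC(C)=CCC/C(C)=C/CC/C(C)=C/CO | starting material
26 | (2E,6E)-farnesyl acetate | CC(C)=CCC/C(C)=C/CC/C(C)=C/COC(C)=O | intermediate
27 | (2E,6E,10E)-12-hydroxyfarnesyl acetate | C/C(=C\CC/C(C)=C/CC/C(C)=C/COC(C)=O)CO | intermediate
28 | (2E,6E,10E)-12-(tert-butyldimethylsilyloxy)farnesyl acetate | C/C(=C\CC/C(C)=C/CC/C(C)=C/COC(C)=O)CO[Si](C)(C)C(C)(C)C | intermediate
29 | (2E,6E,10E)-12-(tert-butyldimethylsilyloxy)farnesol | C/C(=C\CC/C(C)=C/CC/C(C)=C/CO)CO[Si](C)(C)C(C)(C)C | intermediate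
30 | (2E,6E,10E)-12-(tert-butyldimethylsilyloxy)farnesyl bromide | C/C(=C\CC/C(C)=C/CC/C(C)=C/CBr)CO[Si](C)(C)C(C)(C)C | intermediate
31 | trilithio derivative of 24 (C-11 carbanion; O-3 and O-8 alkoxides) | [Li+].[Li+].[Li+].O=S(=O)(c1ccccc1)[CH-][C@@H]1[C@@]2(C)CC[C@H]([O-])C(C)(C)[C@H]2CC[C@@]1(C)[O-] | intermediate
32 | 11-(phenylsulfonyl)-30-O-(tert-butyldimethylsilyl) derivative of the target (C-11 epimers) | C/C(=C\CC/C(C)=C/CC/C(C)=C/CC(S(=O)(=O)c1ccccc1)[C@@H]1[C@@]2(C)CC[C@H](O)C(C)(C)[C@H]2CC[C@@]1(C)O)CO[Si](C)(C)C(C)(C)C | intermediate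
33 | 30-O-(tert-butyldimethylsilyl) derivative of the target | C/C(=C\CC/C(C)=C/CC/C(C)=C/CC[C@@H]1[C@@]2(C)CC[C@H](O)C(C)(C)[C@H]2CC[C@@]1(C)O)CO[Si](C)(C)C(C)(C)C | intermediate
34 | target (3S,5S,8R,9R,10S; 13E,17E,21E) | C/C(=C\CC/C(C)=C/CC/C(C)=C/CC[C@@H]1[C@@]2(C)CC[C@H](O)C(C)(C)[C@H]2CC[C@@]1(C)O)CO | target

**Step count**

Total: 24 steps. Longest linear sequence: 18 steps (steps 2–16 and 22–24, from geraniol).

**Steps most likely to fail**

Step 10. The cycloaddition of the Z diene may be slow because the inside substituent is compressed in the s-cis conformer, so that desilylation or a 1,5-hydrogen shift of the diene competes on heating. Fallback, setting out from 15: an anionic intramolecular double Michael annulation. LiN(SiMe3)2 in THF at −78 °C would form the kinetic cross-conjugated lithium dienolate F1. This should add through C-2 to the exocyclic C-1, and the resulting lactone enolate should close onto C-5 of the Z-enone to give the regiodefined lithium C-3/C-4 enolate F2. Trapping F2 in the same flask with MeI would give 18, where the route is rejoined (steps 10 and 11 are replaced). The ring-fusion outcome of this stepwise closure would have to be confirmed.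

Step 8. The basic ylide may add in conjugate fashion to the methylene lactone, or the olefination may lose Z selectivity. Fallback, setting out from 7, so that the ylide never meets the lactone: persilylation with Et3SiOTf/2,6-lutidine would give the tris(triethylsilyl) ether F3. Ozonolysis of its trisubstituted alkene would give the aldehyde F4, and the same Stork–Zhao olefination would give the Z-vinyl iodide F5. PPTS in MeOH would remove only the two primary silyl ethers to give the diol F6, and MnO2 oxidative lactonisation would then give 13, where the route is rejoined.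

Step 11. Proton transfer between the naked enolate and the product ketone may lead to methylation at C-2, or O-methylation may compete at the hindered C-4. Fallback, setting out from 17: Simmons–Smith cyclopropanation of the silyl enol ether (Et2Zn, CH2I2) would give the siloxycyclopropane F7. Mild acid (TsOH, wet CH2Cl2) should open the bond between C-3 and the new CH2, which turns that carbon into the second C-4 methyl and gives 18, where the route is rejoined.

**Further compounds**

F1 | step 10 | lithium dienolate of 15 | [Li]OC(=C)/C(C)=C\CC[C@@](C)(O[Si](CC)(CC)CC)[C@@H]1COC(=O)C1=C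
F2 | step 10 | lithium C-3 enolate of 14-nor-8α-(triethylsilyloxy)-5β-drim-3-en-15,11-olide | O=C1OC[C@@H]2[C@]13CCC(O[Li])=C(C)[C@H]3CC[C@@]2(C)O[Si](CC)(CC)CC
F3 | step 8 | tris(triethylsilyl) ether of 7 | CC(C)=CCC[C@@](C)(O[Si](CC)(CC)CC)[C@H](CO[Si](CC)(CC)CC)C(=C)CO[Si](CC)(CC)CC
F4 | step 8 | (4R,5S)-6-methylidene-4-methyl-4,7-bis(triethylsilyloxy)-5-[(triethylsilyloxy)methyl]heptanal | O=CCC[C@@](C)(O[Si](CC)(CC)CC)[C@H](CO[Si](CC)(CC)CC)C(=C)CO[Si](CC)(CC)CC
F5 | step 8 | Z-vinyl iodide from F4 | C/C(I)=C/CC[C@@](C)(O[Si](CC)(CC)CC)[C@H](CO[Si](CC)(CC)CC)C(=C)CO[Si](CC)(CC)CC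
F6 | step 8 | 1,4-diol from F5 (tertiary silyl ether kept) | C/C(I)=C/CC[C@@](C)(O[Si](CC)(CC)CC)[C@H](CO)C(=C)CO
F7 | step 11 | siloxycyclopropane from 17 (3,4-methano adduct; either face) | O=C1OC[C@@H]2[C@]13CCC4(O[Si](CC)(CC)CC)CC4(C)[C@H]3CC[C@@]2(C)O[Si](CC)(CC)CC
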